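**Read across.**

| flask | substrate | partner | remark | time |
|---|---|---|---|---|
| south-west | 7 mM | 7.5 mM | run made earlier |  |
| south | 11 mM | 7.5 mM | run made earlier |  |
| flask | 5.0 mM | 7.50 mM |  | 40 min |

| run | time / min | intermediate B / % | target / % | substrate / % |
|---|---|---|---|---|
| south-west | 0.417 | 3.6 | 1.5 | 40.5 |
| south-west | 1.50 | 9.3 | 1.2 | 9.1 |
| south-west | 6.00 | 5.3 | 1.1 | 0.7 |
| south-west | 25.0 | 0.5 | 1.6 | 0.6 |
| south | 0.417 | 3.6 | 1.9 | 40.8 |
| south | 1.50 | 9.1 | 0.7 | 10.2 |
| south | 6.00 | 8.0 | 0.6 | 2.3 |
| south | 25.0 | 6.1 | 0.8 | 0 |

(standard deviation of a reading: 0.3 percentage points)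

- the moment within 40 min at which there is most intermediate B
- the amount of intermediate B, in percent of the substrate charged, at that time



Compare the south-west and south runs at 1.50 min, the highest reading of intermediate B in each: 9.3% and 9.1%. The gap is smaller than one standard deviation, though the substrate charges differ by 4.00 mM.

**Two extremes.** In one version of the flask, partner stays at its charge until the peak, so the peak, as a percentage, ignores [substrate]. In the other, partner counts as what substrate leaves: 0.500 mM in the south-west run, 2.50 mM in this flask, and nothing in the south run, which is short by 3.50 mM. The two readings stand close together, as in the first version.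

**My reckoning.** So start from the first version and correct it with the peak drift, the fall in the highest reading of intermediate B per mM of substrate, as a fraction of the charge 5.00 × 10⁻⁴ mM⁻¹, a value read from two scattered readings. The first answer is the south-west reading; going round once with the drift gives 9.40% for this flask, and I keep the time 1.50 min.

**The forecast.** It gives 1.3 min and 7.5%, lower than my estimate, on the ground that “B is consumed by leftover partner”.

**The flask.** Intermediate B in this flask peaks at 1.65 min with 9.59%.

    substrate + partner → target (k = 1.02 M⁻¹ s⁻¹)
    substrate ⇌ intermediate A (K = 1.84, k = 0.0211 s⁻¹)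
    substrate → side product A (k = 0.0114 s⁻¹)
    target ⇌ isomer of the product (K = 23.0, k = 0.237 s⁻¹)
    partner + intermediate B → side product B (k = 3.37 M⁻¹ s⁻¹)
    intermediate B ⇌ intermediate C (K = 0.490, k = 0.131 s⁻¹)
    partner + intermediate A → intermediate B (k = 2.33 M⁻¹ s⁻¹)

**Next flask.** This flask stands 0.19 percentage points above the estimate. Carried from the south-west reading to the neighbouring flask with [substrate] at 20 mM, the drift gives 8.65%. That neighbouring flask holds 0.375 equiv of partner to substrate, and partner, its limiting reagent, is down to 0% at 40.0 min. Its peak of intermediate B is 8.37%.

The runs were generated by integration with constants of no real substance; scatter was added.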